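**Retrosynthetic overview**

1. Target 12 ⇐ PMB ether 11 (DDQ) ⇐ cis-fused cyclic carbonate 10 (palladium/B(OMe)3, net retention, methylates only the allylic oxygen) ⇐ cis-diol 9 ⇐ diene dibenzoate 8 (anti dihydroxylation).
2. 8 ⇐ dienediol 7 (both benzoates in one acylation) ⇐ oxanorbornadiene ester 3 by exo oxa-Michael addition of PMB alkoxide, E1cB opening of the oxygen bridge and ester reduction in one flask (sets O-5/O-6 cis and tells them apart).
3. 3 ⇐ furan 1 + methyl propiolate 2 by a catalytic enantioselective [4+2]; this one operation closes the carbocycle and the second oxolane ring of the 7-oxabicyclo[2.2.1] core and is the only C–C bond-forming step.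
4. Ring order: oxa-bridged bicycle (step 1) → bridge opened to the lone cyclohexadiene (step 2) → temporary carbonate ring closed (step 5) and opened (step 6); the phenyl rings arrive intact in BzCl and 4-methoxybenzyl alcohol.

Assumption: in step 1 the (S)-catalyst is taken to give the (1R,4S) adduct; if the sense of induction proves opposite, the (R)-catalyst is used and nothing else changes.

**Route**

Step 1
Reactants: 1 furan; 2 methyl propiolate (methyl prop-2-ynoate)
Product: 3 methyl (1R,4S)-7-oxabicyclo[2.2.1]hepta-2,5-diene-2-carboxylate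
Conditions: (S)-1-(2-methylphenyl)-3,3-diphenyltetrahydro-1H,3H-pyrrolo[1,2-c][1,3,2]oxazaborole (C24H24BNO, 10 mol %), AlBr3 (8 mol %), furan (5 equiv), CH2Cl2, −78 → −40 °C; Et3N quench, cold work-up
Reagents that add atoms: none
Why: Proposed new method: the AlBr3-activated oxazaborolidinium Lewis acid binds the ester carbonyl of 2 and screens one π-face, so furan adds in a Diels–Alder [4+2] cycloaddition that closes the carbocycle and a second oxolane ring in one operation and fixes both bridgeheads as (1R,4S); the closest known reactions are the enantioselective Diels–Alder of furan with 2,2,2-trifluoroethyl acrylate under this catalyst type and the racemic AlCl3-promoted furan/methyl propiolate cycloaddition.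

Step 2
Reactants: 3 methyl (1R,4S)-7-oxabicyclo[2.2.1]hepta-2,5-diene-2-carboxylate; 4 4-methoxybenzyl alcohol
Product: 7 (1S,6R)-5-(hydroxymethyl)-6-[(4-methoxyphenyl)methoxy]cyclohexa-2,4-dien-1-ol, via lithium ester enolate 5 (not isolated), via lithium dienol alkoxide 6 (not isolated)
Conditions: 4 (1.15 equiv), n-BuLi (1.1 equiv), THF, −78 °C; add 3, −78 → −40 °C; then i-Bu2AlH (4 equiv), −78 → 0 °C; aq. potassium sodium tartrate
Reagents that add atoms: none
Why: Proposed new method: the lithium alkoxide of 4 adds to the strained enoate carbon C3 from the exo face, syn to the oxygen bridge (oxa-Michael), the ester enolate then expels the bridging oxygen from C1 (E1cB ring opening, the reaction type used with LiN(SiMe3)2 on 7-oxanorbornene-2-carboxylates en route to shikimates), which sets the new C–O bond cis to the freed hydroxyl while the C4 stereocentre of 3 is kept, and i-Bu2AlH reduces the dienoate 1,2 before it can aromatise.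

Step 3
Reactants: 7 (1S,6R)-5-(hydroxymethyl)-6-[(4-methoxyphenyl)methoxy]cyclohexa-2,4-dien-1-ol
Product: 8 [(5S,6R)-5-(benzoyloxy)-6-[(4-methoxyphenyl)methoxy]cyclohexa-1,3-dien-1-yl]methyl benzoate
Conditions: BzCl (2.4 equiv), pyridine, 4-(dimethylamino)pyridine (5 mol %), CH2Cl2, 0 °C
Reagents that add atoms: benzoyl chloride, O=C(Cl)c1ccccc1
Why: Einhorn-type O-acylation with nucleophilic catalysis converts the primary allylic and the secondary hydroxyl into benzoates under mild base, leaving the PMB ether and both stereocentres untouched.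

Step 4
Reactants: 8 [(5S,6R)-5-(benzoyloxy)-6-[(4-methoxyphenyl)methoxy]cyclohexa-1,3-dien-1-yl]methyl benzoate
Product: 9 [(3R,4R,5S,6R)-5-(benzoyloxy)-3,4-dihydroxy-6-[(4-methoxyphenyl)methoxy]cyclohex-1-en-1-yl]methyl benzoate
Conditions: OsO4 (2 mol %), N-methylmorpholine N-oxide (1.2 equiv), citric acid (1 equiv), t-BuOH/H2O (1:1), 0 °C → rt
Reagents that add atoms: N-methylmorpholine N-oxide, C[N+]1([O-])CCOCC1; water, O (oxygen passed on by catalytic OsO4, O=[Os](=O)(=O)=O)
Why: Upjohn syn-dihydroxylation: OsO4 adds to the less hindered disubstituted C3=C4 alkene on the face opposite the 5-benzoate and 6-PMB ether (Kishi's rule), giving the 3,4-cis-diol trans to O-5, while the trisubstituted C1=C2 alkene, deactivated and shielded by two allylic C–O bonds, is left.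

Step 5
Reactants: 9 [(3R,4R,5S,6R)-5-(benzoyloxy)-3,4-dihydroxy-6-[(4-methoxyphenyl)methoxy]cyclohex-1-en-1-yl]methyl benzoate
Product: 10 [(3aR,4R,5R,7aR)-4-(benzoyloxy)-5-[(4-methoxyphenyl)methoxy]-2-oxo-3a,4,5,7a-tetrahydro-1,3-benzodioxol-6-yl]methyl benzoate
Conditions: 1,1'-carbonyldiimidazole (1.5 equiv), CH2Cl2, 0 °C → rt
Reagents that add atoms: 1,1'-carbonyldiimidazole, O=C(n1ccnc1)n1ccnc1
Why: Double acyl substitution on 1,1'-carbonyldiimidazole ties the cis-3,4-diol into a cis-fused five-membered carbonate, which turns the allylic oxygen into a leaving group without touching any stereocentre.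

Step 6
Reactants: 10 [(3aR,4R,5R,7aR)-4-(benzoyloxy)-5-[(4-methoxyphenyl)methoxy]-2-oxo-3a,4,5,7a-tetrahydro-1,3-benzodioxol-6-yl]methyl benzoate
Product: 11 [(3R,4R,5S,6R)-5-(benzoyloxy)-4-hydroxy-3-methoxy-6-[(4-methoxyphenyl)methoxy]cyclohex-1-en-1-yl]methyl benzoate
Conditions: Pd(PPh3)4 (5 mol %), B(OMe)3 (2 equiv), THF, 0 °C → rt; aqueous work-up
Reagents that add atoms: trimethyl borate, COB(OC)OC
Why: Tsuji–Trost-type decarboxylative allylic etherification: zerovalent palladium ionises only the allylic carbonate C–O bond with inversion and CO2 is lost, the neighbouring alkoxide binds B(OMe)3 and the borate hands methoxide to the proximal allyl terminus anti to palladium (second inversion), so methylation is confined to O-3 with net retention, i.e. methoxy cis to the 4-hydroxyl.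

Step 7
Reactants: 11 [(3R,4R,5S,6R)-5-(benzoyloxy)-4-hydroxy-3-methoxy-6-[(4-methoxyphenyl)methoxy]cyclohex-1-en-1-yl]methyl benzoate
Product: 12 [(3R,4R,5R,6R)-5-(benzoyloxy)-4,6-dihydroxy-3-methoxycyclohex-1-en-1-yl]methyl benzoate (target)
Conditions: DDQ (1.3 equiv), CH2Cl2/H2O (18:1), 0 °C
Reagents that add atoms: none
Why: Oxidative PMB ether cleavage by DDQ (hydride abstraction to the oxocarbenium ion, then hydrolysis) frees the 6-hydroxyl under neutral conditions that leave the benzoates, the allylic methyl ether, the alkene and all four stereocentres intact.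

**Compound list**

1 | furan | c1ccoc1 | starting material
2 | methyl propiolate (methyl prop-2-ynoate) | COC(=O)C#C | starting material
3 | methyl (1R,4S)-7-oxabicyclo[2.2.1]hepta-2,5-diene-2-carboxylate | COC(=O)C1=C[C@@H]2C=C[C@H]1O2 | intermediate
4 | 4-methoxybenzyl alcohol | COc1ccc(CO)cc1 | starting material
5 | lithium ester enolate of methyl (1R,3R,4S)-3-[(4-methoxyphenyl)methoxy]-7-oxabicyclo[2.2.1]hept-5-ene-2-carboxylate (exo oxa-Michael adduct) | COC([O-])=C1[C@@H](OCc2ccc(OC)cc2)[C@@H]2C=C[C@H]1O2.[Li+] | intermediate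
6 | lithium alkoxide of methyl (5S,6R)-5-hydroxy-6-[(4-methoxyphenyl)methoxy]cyclohexa-1,3-diene-1-carboxylate | COC(=O)C1=CC=C[C@H]([O-])[C@@H]1OCc1ccc(OC)cc1.[Li+] | intermediate
7 | (1S,6R)-5-(hydroxymethyl)-6-[(4-methoxyphenyl)methoxy]cyclohexa-2,4-dien-1-ol | OCC1=CC=C[C@H](O)[C@@H]1OCc1ccc(OC)cc1 | intermediate
8 | [(5S,6R)-5-(benzoyloxy)-6-[(4-methoxyphenyl)methoxy]cyclohexa-1,3-dien-1-yl]methyl benzoate | O=C(OCC1=CC=C[C@H](OC(=O)c2ccccc2)[C@@H]1OCc1ccc(OC)cc1)c1ccccc1 | intermediate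
9 | [(3R,4R,5S,6R)-5-(benzoyloxy)-3,4-dihydroxy-6-[(4-methoxyphenyl)methoxy]cyclohex-1-en-1-yl]methyl benzoate | O[C@@H]1C=C(COC(=O)c2ccccc2)[C@@H](OCc2ccc(OC)cc2)[C@@H](OC(=O)c2ccccc2)[C@@H]1O | intermediate
10 | [(3aR,4R,5R,7aR)-4-(benzoyloxy)-5-[(4-methoxyphenyl)methoxy]-2-oxo-3a,4,5,7a-tetrahydro-1,3-benzodioxol-6-yl]methyl benzoate | O=C1O[C@@H]2C=C(COC(=O)c3ccccc3)[C@@H](OCc3ccc(OC)cc3)[C@@H](OC(=O)c3ccccc3)[C@@H]2O1 | intermediate
11 | [(3R,4R,5S,6R)-5-(benzoyloxy)-4-hydroxy-3-methoxy-6-[(4-methoxyphenyl)methoxy]cyclohex-1-en-1-yl]methyl benzoate | CO[C@@H]1C=C(COC(=O)c2ccccc2)[C@@H](OCc2ccc(OC)cc2)[C@@H](OC(=O)c2ccccc2)[C@@H]1O | intermediate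
12 | [(3R,4R,5R,6R)-5-(benzoyloxy)-4,6-dihydroxy-3-methoxycyclohex-1-en-1-yl]methyl benzoate | CO[C@@H]1C=C(COC(=O)c2ccccc2)[C@@H](O)[C@@H](OC(=O)c2ccccc2)[C@@H]1O | target

**Summary**

Total step count: 7. Longest linear sequence: 7 steps (from 1 and 2 to 12).

Steps most likely to fail, each with a fallback:

Step 1 (enantioselective cycloaddition). An alkynoate/furan pair has not been run with this catalyst type, and the Lewis acid may isomerise 3 to methyl hydroxybenzoates. The fallback replaces catalyst control by a covalent auxiliary with diastereomer separation. It sets out from 1: propiolic acid is esterified with (1R,2S,5R)-menthol (DCC, 4-(dimethylamino)pyridine) to (1R,2S,5R)-menthyl prop-2-ynoate F1. AlCl3 (1 equiv, CH2Cl2, −20 °C) promotes its cycloaddition with 1, and the two diastereomeric adducts are separated by chromatography or crystallisation, keeping (1R,2S,5R)-menthyl (1R,4S)-7-oxabicyclo[2.2.1]hepta-2,5-diene-2-carboxylate F2 and discarding its (1S,4R)-bicyclic diastereomer F3. F2 goes through the step 2 conditions by way of the menthyl lithium ester enolate F4 and the menthyl lithium dienol alkoxide F5; i-Bu2AlH cleaves the menthyl ester reductively and the route is rejoined at 7.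

Step 2 (oxa-Michael/E1cB cascade). Retro-Michael reaction, attack of the alkoxide on the ester, or base-induced aromatisation of 6 could compete. The fallback builds the C3–O bond through a C–B bond and separates the two events. It sets out from 3: copper-catalysed exo conjugate borylation (CuCl 5 mol %, NaOt-Bu, bis[2-(diphenylphosphino)phenyl] ether, B2pin2, MeOH, THF) gives methyl (1R,2R,3R,4R)-3-(4,4,5,5-tetramethyl-1,3,2-dioxaborolan-2-yl)-7-oxabicyclo[2.2.1]hept-5-ene-2-carboxylate F6. NaBO3·4H2O oxidises it with retention to methyl (1R,2R,3R,4S)-3-hydroxy-7-oxabicyclo[2.2.1]hept-5-ene-2-carboxylate F7. 4-Methoxybenzyl 2,2,2-trichloroacetimidate with La(OTf)3 (5 mol %) gives methyl (1R,2S,3R,4S)-3-[(4-methoxyphenyl)methoxy]-7-oxabicyclo[2.2.1]hept-5-ene-2-carboxylate F8. LiN(SiMe3)2 (THF, −78 °C) deprotonates C2 and the route is rejoined at enolate 5, which opens to 6 and is reduced to 7 as before.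

Step 6 (palladium-mediated methoxylation). The primary allylic benzoate may ionise or eliminate from the allyl-palladium species, and palladium must approach the face carrying the PMB ether. The fallback avoids allyl-palladium chemistry by protect–alkylate–deprotect. It sets out from 9 and leaves out 10: selective silylation of the equatorial 4-hydroxyl (t-BuMe2SiCl, i-Pr2NEt, 2-aminoethyl diphenylborinate 10 mol %, MeCN) gives [(3R,4R,5R,6R)-5-(benzoyloxy)-4-[(tert-butyldimethylsilyl)oxy]-3-hydroxy-6-[(4-methoxyphenyl)methoxy]cyclohex-1-en-1-yl]methyl benzoate F9. MeOTf with 2,6-di-tert-butyl-4-methylpyridine (CH2Cl2, 0 °C) methylates the remaining allylic hydroxyl without acyl migration to give [(3R,4R,5R,6R)-5-(benzoyloxy)-4-[(tert-butyldimethylsilyl)oxy]-3-methoxy-6-[(4-methoxyphenyl)methoxy]cyclohex-1-en-1-yl]methyl benzoate F10. HF·pyridine (THF, 0 °C) removes the silyl group and the route is rejoined at 11.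

**Further compounds**

F1 | step 1 | (1R,2S,5R)-menthyl prop-2-ynoate | CC(C)[C@@H]1CC[C@@H](C)C[C@H]1OC(=O)C#C
F2 | step 1 | (1R,2S,5R)-menthyl (1R,4S)-7-oxabicyclo[2.2.1]hepta-2,5-diene-2-carboxylate | CC(C)[C@@H]1CC[C@@H](C)C[C@H]1OC(=O)C1=C[C@@H]2C=C[C@H]1O2
F3 | step 1 | (1R,2S,5R)-menthyl (1S,4R)-7-oxabicyclo[2.2.1]hepta-2,5-diene-2-carboxylate (unwanted diastereomer) | CC(C)[C@@H]1CC[C@@H](C)C[C@H]1OC(=O)C1=C[C@H]2C=C[C@@H]1O2
F4 | step 1 | lithium ester enolate of (1R,2S,5R)-menthyl (1R,3R,4S)-3-[(4-methoxyphenyl)methoxy]-7-oxabicyclo[2.2.1]hept-5-ene-2-carboxylate | CC(C)[C@@H]1CC[C@@H](C)C[C@H]1OC([O-])=C1[C@@H](OCc2ccc(OC)cc2)[C@@H]2C=C[C@H]1O2.[Li+]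
F5 | step 1 | lithium alkoxide of (1R,2S,5R)-menthyl (5S,6R)-5-hydroxy-6-[(4-methoxyphenyl)methoxy]cyclohexa-1,3-diene-1-carboxylate | CC(C)[C@@H]1CC[C@@H](C)C[C@H]1OC(=O)C1=CC=C[C@H]([O-])[C@@H]1OCc1ccc(OC)cc1.[Li+]
F6 | step 2 | methyl (1R,2R,3R,4R)-3-(4,4,5,5-tetramethyl-1,3,2-dioxaborolan-2-yl)-7-oxabicyclo[2.2.1]hept-5-ene-2-carboxylate | COC(=O)[C@@H]1[C@@H](B3OC(C)(C)C(C)(C)O3)[C@@H]2C=C[C@H]1O2
F7 | step 2 | methyl (1R,2R,3R,4S)-3-hydroxy-7-oxabicyclo[2.2.1]hept-5-ene-2-carboxylate | COC(=O)[C@@H]1[C@@H](O)[C@@H]2C=C[C@H]1O2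
F8 | step 2 | methyl (1R,2S,3R,4S)-3-[(4-methoxyphenyl)methoxy]-7-oxabicyclo[2.2.1]hept-5-ene-2-carboxylate | COC(=O)[C@@H]1[C@@H](OCc3ccc(OC)cc3)[C@@H]2C=C[C@H]1O2
F9 | step 6 | [(3R,4R,5R,6R)-5-(benzoyloxy)-4-[(tert-butyldimethylsilyl)oxy]-3-hydroxy-6-[(4-methoxyphenyl)methoxy]cyclohex-1-en-1-yl]methyl benzoate | O[C@@H]1C=C(COC(=O)c2ccccc2)[C@@H](OCc2ccc(OC)cc2)[C@@H](OC(=O)c2ccccc2)[C@@H]1O[Si](C)(C)C(C)(C)C
F10 | step 6 | [(3R,4R,5R,6R)-5-(benzoyloxy)-4-[(tert-butyldimethylsilyl)oxy]-3-methoxy-6-[(4-methoxyphenyl)methoxy]cyclohex-1-en-1-yl]methyl benzoate | CO[C@@H]1C=C(COC(=O)c2ccccc2)[C@@H](OCc2ccc(OC)cc2)[C@@H](OC(=O)c2ccccc2)[C@@H]1O[Si](C)(C)C(C)(C)C
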